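All runs stem from a simulated flask for substances that don't exist, and the scatter is random.

An order taken from slopes between readings compares rates at different conversions, so the number can look like a plain first order when the flask is not one. Times at equal conversion avoid this: if the rate at each conversion up to a given one goes as [X]^n, the time to reach it goes as [X]^−n.

common to all: G 0.19 mM

| flask | D | Z | X | remark |
|---|---|---|---|---|
| Thursday's | 10 mM | 10 mM | 0.12 mM | run made earlier |
| Wednesday's | 10 mM | 10 mM | 0.19 mM | run made earlier |
| Sunday's | 15 mM | 10 mM | 0.25 mM | run made earlier |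
| flask | 10 mM | 10.0 mM | 0.25 mM |  |

| run | time / h | L / % |
|---|---|---|
| Thursday's | 1.00 | 2.4 |
| Thursday's | 3.00 | 6.4 |
| Thursday's | 5.00 | 10.5 |
| Thursday's | 8.00 | 14.3 |
| Wednesday's | 1.00 | 3.9 |
| Wednesday's | 3.00 | 9.6 |
| Wednesday's | 5.00 | 15.5 |
| Wednesday's | 8.00 | 22.7 |
| Sunday's | 1.00 | 5.2 |
| Sunday's | 3.00 | 13.8 |
| Sunday's | 5.00 | 19.8 |
| Sunday's | 8.00 | 27.1 |

(readings scatter by 0.5 percentage points)

- apparent order in X when 20% of the D are converted (percent change of the rate of making L for one percent more X charged)

- the earlier runs were read with a standard deviation of 0.5 percentage points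

Two extreme flasks can be solved in the head. If G stands idle, n is one. Wednesday's run passes Thursday's last reading of 14.3% at 4.59 h, so Thursday's run should need 7.27 h. If G takes X one for one, the working X is [X] − [G], and the order in this flask is 4.17. But Thursday's run charged less X than G, so it should make no L, and it made L.

The real flask lies between these extremes, close to the first, so only the correction to one needs reckoning. Thursday's run took 8.00 h, which gives the time-scaled order, the exponent that carries the time to equal conversion from one [X] to another, as 1.21. This is a reading with the scatter of 0.5 points behind it, and it assumes n holds above [G]. Wednesday's run reaches 20% at 6.88 h, so this flask, with the same [D], should reach it at 4.94 h, against 5.23 h at order one.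

The forecast gave 1.05, within 0.75 to 1.35, noting “If it is product inhibition, the order stays at 1.”, while the reckoning here stays at n, higher. The flask gives 1.2.

    J → X + L (k = 428 h⁻¹)
    J + Z → E (k = 189 M⁻¹ h⁻¹)
    D + X ⇌ J (K = 48.7 M⁻¹, k = 212 M⁻¹ h⁻¹)
    X + G ⇌ Q (K = 3410 M⁻¹, k = 415 M⁻¹ h⁻¹)

This flask holds L 19.9% at 5.00 h, against the 4.94 h reckoned for 20%. For Sunday's run, n turns Wednesday's 6.79 h to 19.8% into 4.88 h; that scaling ignores the change of [D] from 10 mM to 15 mM, and Sunday's run read that percentage at 5.00 h. At 4.04 h in this flask, the forward step of D with X, taken alone, runs 30 times faster than the forward step of X with G alone. Even so, at 5.00 h the off-cycle form Q holds more of the catalyst charged than E, 20.5% against 3.52%.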